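**Plan**

1. Locants: ring C1 (CH carrying the chain), C2 (CH2), C3 (CHCl), C4 (C(CH3)OH), C5 (CHOH), C6 (CH–O-angeloyl); chain C7 (bears =CH2), C8 (CH–O-angeloyl), C9 (CH2), C10/C11 (oxirane); β is the ring face of the C1 chain. Feature: C3–C6 all carry a heteroatom and C3 and C6 are 1,4-related across C4/C5, the footprint of O2 added to the termini of a C3=C4–C5=C6 ring diene, i.e. of a 2,3-dioxabicyclo[2.2.2]oct-5-ene.
2. Cuts, last-made bond first: the oxirane O on C10=C11; C3–Cl together with C4–O (a 3,4β-epoxide opened at C3); C5–O with the shift of the ring alkene (Wharton transposition of a 4,5β-epoxy 3-ketone); C9=C10 (cross-metathesis) and C8–C9 (allylboration); C8–O (allylic oxidation of the isopropenyl methyl); both ester C–O bonds; C3–O and C6–O (singlet oxygen [4+2]); the C5=C6 alkene (Shapiro) of (S)-carvone, which supplies C1–C8, the C4 methyl and the C7 methylene.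
3. Forward: carvone gives the ring diene; the peroxide ring closes across C3/C6 (step 3) and is opened to the 6-hydroxy 3-ketone; C6 is esterified with inversion; the chain is grown C8, then C9, then C10/C11; the ring oxygenation is then moved from C3 to C5 and C4 and chloride is brought to C3; the chain oxirane is made last.
4. Stereochemistry: C1 from (S)-carvone; C6 from anti addition of singlet oxygen followed by SN2 inversion; C5 from an epoxidation directed by the 3β-hydroxyl that hydride delivery creates; C4 from a second epoxidation directed by the 5β-hydroxyl; C3 by inversion in the trans-diaxial epoxide opening; C8 from (−)-Ipc2B(allyl); C10 from the L-fructose-derived Shi ketone.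

Key step: step 3

Remark: the target is taken as drawn; in the locants above this is 1R,3S,4S,5S,6S,8S,10S with both 2-methylbut-2-enoates Z, and (S)-(+)-carvone carries the matching C1 configuration.

**Route**

Step 1
Reactants: 1 (S)-(+)-carvone
Product: 2 (S)-carvone tosylhydrazone [N'-[(1E,5S)-2-methyl-5-(prop-1-en-2-yl)cyclohex-2-en-1-ylidene]-4-methylbenzenesulfonohydrazide]
Conditions: TsNHNH2, EtOH, AcOH (cat.), rt
Reagents that add atoms: 4-methylbenzenesulfonohydrazide, Cc1ccc(cc1)S(=O)(=O)NN
Why: Tosylhydrazone formation by condensation at the enone carbonyl is routine for 2-alkylcyclohexenones and touches neither the C1 stereocentre nor the isopropenyl group.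

Step 2
Reactants: 2 (S)-carvone tosylhydrazone
Product: 4 (5S)-2-methyl-5-(prop-1-en-2-yl)cyclohexa-1,3-diene, via dienyllithium 3 (not isolated)
Conditions: MeLi (2.5 equiv), Et2O, 0 °C → rt; H2O quench at 0 °C
Reagents that add atoms: none
Why: Shapiro reaction, in which the second equivalent of MeLi removes the C6 proton syn to the sulfonamide nitrogen, loss of sulfinate and N2 leaves the C5 vinyllithium 3 and water protonates it, so the new alkene appears at C5=C6 in conjugation with C3=C4 while C1 should not be deprotonated under these conditions.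

Step 3
Reactants: 4 (5S)-2-methyl-5-(prop-1-en-2-yl)cyclohexa-1,3-diene
Product: 5 (1S,4S,7R)-5-methyl-7-(prop-1-en-2-yl)-2,3-dioxabicyclo[2.2.2]oct-5-ene (peroxide bridge on the α face of C3 and C6; anti to the isopropenyl group)
Conditions: O2, tetraphenylporphyrin (0.5 mol%), white LED light, CH2Cl2, −78 °C
Reagents that add atoms: dioxygen, O=O
Why: Tetraphenylporphyrin sensitises O2 to its singlet state, which adds suprafacially to the s-cis-locked C3=C4–C5=C6 diene in a concerted [4+2] cycloaddition that forms the C3–O and C6–O bonds together. The closest known reaction is the photooxygenation of cyclohexa-1,3-dienes, among them the isopropyl analogue α-phellandrene, to 2,3-dioxabicyclo[2.2.2]oct-5-enes. The six-membered 1,2-dioxene ring, and with it the bicyclo[2.2.2]octene, closes by this cycloaddition across the diene termini and not by a stepwise exo or endo cyclisation. The two new stereocentres C3 and C6 are set together by the face of attack, which the existing C1 stereocentre governs: its isopropenyl group lies over the β face beside the C6 terminus, so oxygen should enter from the α face. The step needs facial selectivity, which this shielding is expected to give only to a moderate degree (hence the low temperature, removal of the syn isomer by chromatography and its separate use described at the end). It also needs chemoselectivity, which is secured because the cyclic diene reacts with singlet oxygen orders of magnitude faster than the isolated 1,1-disubstituted isopropenyl alkene.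

Step 4
Reactants: 5 (1S,4S,7R)-5-methyl-7-(prop-1-en-2-yl)-2,3-dioxabicyclo[2.2.2]oct-5-ene
Product: 6 (4S,5R)-4-hydroxy-2-methyl-5-(prop-1-en-2-yl)cyclohex-2-en-1-one (C3 ketone; 6α-OH; trans to the isopropenyl group)
Conditions: Et3N (0.5 equiv), CH2Cl2, 0 °C → rt
Reagents that add atoms: none
Why: Kornblum–DeLaMare rearrangement, in which the amine should remove the bridgehead hydrogen at C3 (flanked by the C2 methylene, not by the branched C1), the O–O bond breaks and C3 becomes the ketone, while the C6–O bond and hence the 6α configuration are untouched.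

Step 5
Reactants: 6 (4S,5R)-4-hydroxy-2-methyl-5-(prop-1-en-2-yl)cyclohex-2-en-1-one; 7 angelic acid
Product: 8 (1R,6R)-3-methyl-4-oxo-6-(prop-1-en-2-yl)cyclohex-2-en-1-yl (2Z)-2-methylbut-2-enoate (6β-O-angeloyl; cis to the isopropenyl group)
Conditions: 7 (1.5 equiv), PPh3, DIAD, toluene, 0 °C → rt
Reagents that add atoms: none
Why: Mitsunobu esterification of the allylic alcohol proceeds by SN2 attack of angelate on the oxyphosphonium ion, so C6 is inverted to the β configuration of the target; the hydrogen on C1 is syn to the leaving group, which disfavours E2 loss, and the neutral conditions should leave the Z geometry of the acid alone.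

Step 6
Reactants: 8 (1R,6R)-3-methyl-4-oxo-6-(prop-1-en-2-yl)cyclohex-2-en-1-yl (2Z)-2-methylbut-2-enoate
Product: 9 (1R,6R)-6-(3-hydroxyprop-1-en-2-yl)-3-methyl-4-oxocyclohex-2-en-1-yl (2Z)-2-methylbut-2-enoate
Conditions: SeO2 (0.5 equiv), t-BuOOH (5.5 M in decane, 2 equiv), CH2Cl2, rt
Reagents that add atoms: tert-butyl hydroperoxide, CC(C)(C)OO (terminal oxidant); selenium dioxide, O=[Se]=O (catalytic carrier of the oxygen)
Why: Catalytic SeO2/t-BuOOH allylic oxidation (ene reaction, then [2,3] shift) attacks the only electron-rich alkene, the isopropenyl group, and by the usual preference for CH3 over a ring CH oxidises its methyl carbon C8, whereas the enone and the angelate are electron-poor and react far more slowly.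

Step 7
Reactants: 9 (1R,6R)-6-(3-hydroxyprop-1-en-2-yl)-3-methyl-4-oxocyclohex-2-en-1-yl (2Z)-2-methylbut-2-enoate
Product: 10 (1R,6R)-3-methyl-4-oxo-6-(3-oxoprop-1-en-2-yl)cyclohex-2-en-1-yl (2Z)-2-methylbut-2-enoate
Conditions: Dess–Martin periodinane, CH2Cl2, 0 °C → rt
Reagents that add atoms: none
Why: Dess–Martin oxidation of the only hydroxyl, a primary allylic alcohol, gives the α-substituted acrolein without forming a stereocentre or touching the esters and alkenes.

Step 8
Reactants: 10 (1R,6R)-3-methyl-4-oxo-6-(3-oxoprop-1-en-2-yl)cyclohex-2-en-1-yl (2Z)-2-methylbut-2-enoate; 11 (−)-B-allyldiisopinocampheylborane [(−)-Ipc2B(allyl)]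
Product: 13 (1R,6R)-6-[(3S)-3-hydroxyhexa-1,5-dien-2-yl]-3-methyl-4-oxocyclohex-2-en-1-yl (2Z)-2-methylbut-2-enoate, via borinate ester 12 (not isolated)
Conditions: 11 (1 M in pentane, 1.3 equiv), Et2O, −78 °C; then HOCH2CH2NH2, rt
Reagents that add atoms: none
Why: Brown allylboration through a chair (Zimmerman–Traxler) transition state, in which the isopinocampheyl groups derived from (+)-α-pinene direct allyl to the Si face of the aldehyde and so set C8 as S (the sense known for benzaldehyde and 2-substituted acroleins); the aldehyde reacts far faster than the hindered ring enone at −78 °C and the non-oxidative ethanolamine work-up spares the enone.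

Step 9
Reactants: 13 (1R,6R)-6-[(3S)-3-hydroxyhexa-1,5-dien-2-yl]-3-methyl-4-oxocyclohex-2-en-1-yl (2Z)-2-methylbut-2-enoate; 7 angelic acid
Product: 15 (3S)-2-[(1R,2R)-4-methyl-2-{[(2Z)-2-methylbut-2-enoyl]oxy}-5-oxocyclohex-3-en-1-yl]hexa-1,5-dien-3-yl (2Z)-2-methylbut-2-enoate, via mixed anhydride 14 (not isolated)
Conditions: 7 (2 equiv), 2,4,6-Cl3C6H2COCl, Et3N, toluene, rt; then 13, 75 °C
Reagents that add atoms: none
Why: Yamaguchi-type esterification through the 2,4,6-trichlorobenzoyl mixed anhydride, run without DMAP, transfers the angeloyl group to O8 with retention at C8 and without the Z-to-E isomerisation that nucleophilic catalysts cause.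

Step 10
Reactants: 15 (3S)-2-[(1R,2R)-4-methyl-2-{[(2Z)-2-methylbut-2-enoyl]oxy}-5-oxocyclohex-3-en-1-yl]hexa-1,5-dien-3-yl (2Z)-2-methylbut-2-enoate; 16 2-methylbut-2-ene
Product: 17 (3S)-6-methyl-2-[(1R,2R)-4-methyl-2-{[(2Z)-2-methylbut-2-enoyl]oxy}-5-oxocyclohex-3-en-1-yl]hepta-1,5-dien-3-yl (2Z)-2-methylbut-2-enoate
Conditions: (H2IMes)(PCy3)Cl2Ru=CHPh (second-generation Grubbs catalyst, 5 mol%), 16/CH2Cl2 (1:1), 40 °C, sealed tube
Reagents that add atoms: none
Why: Olefin cross-metathesis with 2-methylbut-2-ene turns the monosubstituted alkene into the trisubstituted C10=C11 alkene, while the hindered C7 methylene, the enone and the angelates are too encumbered or electron-poor to engage the ruthenium carbene.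

Step 11
Reactants: 17 (3S)-6-methyl-2-[(1R,2R)-4-methyl-2-{[(2Z)-2-methylbut-2-enoyl]oxy}-5-oxocyclohex-3-en-1-yl]hepta-1,5-dien-3-yl (2Z)-2-methylbut-2-enoate
Product: 18 (3S)-2-[(1R,2R,5R)-5-hydroxy-4-methyl-2-{[(2Z)-2-methylbut-2-enoyl]oxy}cyclohex-3-en-1-yl]-6-methylhepta-1,5-dien-3-yl (2Z)-2-methylbut-2-enoate (3β-OH)
Conditions: NaBH4, CeCl3·7H2O, MeOH, −78 → −40 °C
Reagents that add atoms: none
Why: Luche 1,2-reduction, in which hydride adds axially from the α face, anti to the axial 6β ester and as in the reduction of carvone to cis-carveol, so the new C3 hydroxyl is β (cis to the C1 chain), while esters and isolated alkenes are inert.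

Step 12
Reactants: 18 the 3β-alcohol
Product: 19 4β,5β-epoxy-3β-alcohol (β-oxirane across C4–C5 of 18; 6β-O-angeloyl; 8S-O-angeloyl; C10=C11 alkene)
Conditions: VO(acac)2 (5 mol%), t-BuOOH (5.5 M in decane), CH2Cl2, 0 °C → rt
Reagents that add atoms: tert-butyl hydroperoxide, CC(C)(C)OO
Why: Vanadium-catalysed hydroxyl-directed epoxidation delivers oxygen from the vanadate ester of the 3β-hydroxyl to the β face of C4=C5, which sets C5–O as β, while the chain alkenes (no free allylic hydroxyl) and the electron-poor angelates are not epoxidised.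

Step 13
Reactants: 19 the 4β,5β-epoxy-3β-alcohol
Product: 20 4β,5β-epoxy-3-ketone (6β-O-angeloyl; 8S-O-angeloyl; C10=C11 alkene)
Conditions: Dess–Martin periodinane, pyridine, CH2Cl2, 0 °C → rt
Reagents that add atoms: none
Why: Dess–Martin oxidation of the secondary epoxy alcohol gives the α,β-epoxy ketone under buffered conditions, and the quaternary C4 cannot epimerise.

Step 14
Reactants: 20 the 4β,5β-epoxy-3-ketone
Product: 22 transposed allylic alcohol (C3=C4 alkene; 5β-OH; 6β-O-angeloyl; 8S-O-angeloyl; C10=C11 alkene), via epoxy hydrazone 21 (not isolated)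
Conditions: N2H4·H2O (3 equiv), AcOH (0.5 equiv), MeOH, 0 °C → rt
Reagents that add atoms: none
Why: Wharton transposition, in which the hydrazone 21 opens the oxirane to an alkenyl diazene that loses N2, so the alkene appears at C3=C4 and the oxirane oxygen stays on C5 with its β configuration, as in the conversion of carvone oxide into carveol.

Step 15
Reactants: 22 the transposed allylic alcohol
Product: 23 3β,4β-epoxy-5β-alcohol (β-oxirane across C3–C4 of 22)
Conditions: VO(acac)2 (5 mol%), t-BuOOH (5.5 M in decane), CH2Cl2, 0 °C → rt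
Reagents that add atoms: tert-butyl hydroperoxide, CC(C)(C)OO
Why: A second vanadium-catalysed directed epoxidation, in which the 5β-hydroxyl guides oxygen to the β face of C3=C4 (the carveol case) and so sets C4–O as β, again without touching the chain alkenes.

Step 16
Reactants: 23 the 3β,4β-epoxy-5β-alcohol
Product: 24 chlorohydrin (3α-Cl; 4β-OH with 4α-CH3; 5β-OH; 6β-O-angeloyl; 8S-O-angeloyl; C10=C11 alkene)
Conditions: TiCl(OiPr)3 (1.5 equiv), CH2Cl2, 0 °C → rt; aq. tartaric acid work-up
Reagents that add atoms: chlorotitanium triisopropoxide, CC(C)O[Ti](Cl)(OC(C)C)OC(C)C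
Why: Titanium-assisted opening of a 2,3-epoxy alcohol at the carbon remote from the hydroxyl, in which the 5-alkoxide binds titanium and chloride attacks the secondary C3 from the α face with inversion in the trans-diaxial (Fürst–Plattner) sense, giving 3α-Cl and 4β-OH, while alkenes and esters should be inert to this weak Lewis acid.

Step 17
Reactants: 24 the chlorohydrin
Product: 25 target (24 with the 10S oxirane across C10–C11; 1R,3S,4S,5S,6S,8S,10S)
Conditions: L-fructose-derived Shi ketone (1,2:4,5-di-O-isopropylidene-β-L-erythro-2,3-hexodiulo-2,6-pyranose, 1 equiv), KHSO5 (as 2KHSO5·KHSO4·K2SO4), NaHCO3 (pH about 8), Bu4NHSO4 (cat.), MeCN–CH2(OMe)2/aq. Na2EDTA, 0 °C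
Reagents that add atoms: potassium peroxymonosulfate (KHSO5), [K+].[O-]S(=O)(=O)OO
Why: Shi epoxidation, in which the chiral dioxirane formed from the ketone and KHSO5 epoxidises the electron-rich trisubstituted C10=C11 alkene through a spiro transition state and the L-fructose-derived ketone gives the 10S oxirane under reagent control; the 1,1-disubstituted and conjugated alkenes react much more slowly and the near-neutral buffer is chosen to avoid closure of the chlorohydrin and acyl shift.

**Compound list**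

1 | (S)-(+)-carvone, (5S)-2-methyl-5-(prop-1-en-2-yl)cyclohex-2-en-1-one | C=C(C)[C@H]1CC=C(C)C(=O)C1 | starting material
2 | (S)-carvone tosylhydrazone, N'-[(1E,5S)-2-methyl-5-(prop-1-en-2-yl)cyclohex-2-en-1-ylidene]-4-methylbenzenesulfonohydrazide | C=C(C)[C@H]1CC=C(C)/C(=N/NS(=O)(=O)c2ccc(C)cc2)C1 | intermediate
3 | dienyllithium, [(3S)-6-methyl-3-(prop-1-en-2-yl)cyclohexa-1,5-dien-1-yl]lithium (formed in the flask) | C=C(C)[C@H]1CC=C(C)C([Li])=C1 | intermediate
4 | (5S)-2-methyl-5-(prop-1-en-2-yl)cyclohexa-1,3-diene | C=C(C)[C@H]1CC=C(C)C=C1 | intermediate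
5 | (1S,4S,7R)-5-methyl-7-(prop-1-en-2-yl)-2,3-dioxabicyclo[2.2.2]oct-5-ene | C=C(C)[C@H]1C[C@@H]2OO[C@H]1C=C2C | intermediate
6 | (4S,5R)-4-hydroxy-2-methyl-5-(prop-1-en-2-yl)cyclohex-2-en-1-one | C=C(C)[C@H]1CC(=O)C(C)=C[C@@H]1O | intermediate
7 | angelic acid, (2Z)-2-methylbut-2-enoic acid | C/C=C(/C)C(=O)O | starting material
8 | (1R,6R)-3-methyl-4-oxo-6-(prop-1-en-2-yl)cyclohex-2-en-1-yl (2Z)-2-methylbut-2-enoate | C=C(C)[C@H]1CC(=O)C(C)=C[C@H]1OC(=O)/C(C)=C\C | intermediate
9 | (1R,6R)-6-(3-hydroxyprop-1-en-2-yl)-3-methyl-4-oxocyclohex-2-en-1-yl (2Z)-2-methylbut-2-enoate | C=C(CO)[C@H]1CC(=O)C(C)=C[C@H]1OC(=O)/C(C)=C\C | intermediate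
10 | (1R,6R)-3-methyl-4-oxo-6-(3-oxoprop-1-en-2-yl)cyclohex-2-en-1-yl (2Z)-2-methylbut-2-enoate | C=C(C=O)[C@H]1CC(=O)C(C)=C[C@H]1OC(=O)/C(C)=C\C | intermediate
11 | (−)-B-allyldiisopinocampheylborane, (−)-Ipc2B(allyl), from (+)-α-pinene | C=CCB([C@@H]1C[C@@H]2C[C@H]([C@H]1C)C2(C)C)[C@@H]1C[C@@H]2C[C@H]([C@H]1C)C2(C)C | starting material
12 | borinate ester, the O8-diisopinocampheylboryl derivative of 13 (formed in the flask) | C=C([C@H](CC=C)OB([C@@H]2C[C@@H]3C[C@H]([C@H]2C)C3(C)C)[C@@H]2C[C@@H]3C[C@H]([C@H]2C)C3(C)C)[C@H]1CC(=O)C(C)=C[C@H]1OC(=O)/C(C)=C\C | intermediate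
13 | (1R,6R)-6-[(3S)-3-hydroxyhexa-1,5-dien-2-yl]-3-methyl-4-oxocyclohex-2-en-1-yl (2Z)-2-methylbut-2-enoate | C=C([C@H](CC=C)O)[C@H]1CC(=O)C(C)=C[C@H]1OC(=O)/C(C)=C\C | intermediate
14 | mixed anhydride, (2Z)-2-methylbut-2-enoic 2,4,6-trichlorobenzoic anhydride (formed in the flask) | C/C=C(/C)C(=O)OC(=O)c1c(Cl)cc(Cl)cc1Cl | intermediate
15 | (3S)-2-[(1R,2R)-4-methyl-2-{[(2Z)-2-methylbut-2-enoyl]oxy}-5-oxocyclohex-3-en-1-yl]hexa-1,5-dien-3-yl (2Z)-2-methylbut-2-enoate | C=C([C@H](CC=C)OC(=O)/C(C)=C\C)[C@H]1CC(=O)C(C)=C[C@H]1OC(=O)/C(C)=C\C | intermediate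
16 | 2-methylbut-2-ene | CC=C(C)C | starting material
17 | (3S)-6-methyl-2-[(1R,2R)-4-methyl-2-{[(2Z)-2-methylbut-2-enoyl]oxy}-5-oxocyclohex-3-en-1-yl]hepta-1,5-dien-3-yl (2Z)-2-methylbut-2-enoate | C=C([C@H](CC=C(C)C)OC(=O)/C(C)=C\C)[C@H]1CC(=O)C(C)=C[C@H]1OC(=O)/C(C)=C\C | intermediate
18 | (3S)-2-[(1R,2R,5R)-5-hydroxy-4-methyl-2-{[(2Z)-2-methylbut-2-enoyl]oxy}cyclohex-3-en-1-yl]-6-methylhepta-1,5-dien-3-yl (2Z)-2-methylbut-2-enoate (3β-OH) | C=C([C@H](CC=C(C)C)OC(=O)/C(C)=C\C)[C@H]1C[C@@H](O)C(C)=C[C@H]1OC(=O)/C(C)=C\C | intermediate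
19 | 4β,5β-epoxy-3β-alcohol (β-oxirane across C4–C5 of 18) | C=C([C@H](CC=C(C)C)OC(=O)/C(C)=C\C)[C@H]1C[C@@H](O)[C@@]2(C)O[C@H]2[C@H]1OC(=O)/C(C)=C\C | intermediate
20 | 4β,5β-epoxy-3-ketone | C=C([C@H](CC=C(C)C)OC(=O)/C(C)=C\C)[C@H]1CC(=O)[C@@]2(C)O[C@H]2[C@H]1OC(=O)/C(C)=C\C | intermediate
21 | epoxy hydrazone, the C3 hydrazone of 20 (C=N geometry not defined; formed in the flask) | C=C([C@H](CC=C(C)C)OC(=O)/C(C)=C\C)[C@H]1CC(=NN)[C@@]2(C)O[C@H]2[C@H]1OC(=O)/C(C)=C\C | intermediate
22 | transposed allylic alcohol (C3=C4 alkene; 5β-OH; 6β- and 8S-O-angeloyl; C10=C11 alkene) | C=C([C@H](CC=C(C)C)OC(=O)/C(C)=C\C)[C@H]1CC=C(C)[C@@H](O)[C@H]1OC(=O)/C(C)=C\C | intermediate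
23 | 3β,4β-epoxy-5β-alcohol (β-oxirane across C3–C4 of 22) | C=C([C@H](CC=C(C)C)OC(=O)/C(C)=C\C)[C@H]1C[C@H]2O[C@@]2(C)[C@@H](O)[C@H]1OC(=O)/C(C)=C\C | intermediate
24 | chlorohydrin (3α-Cl; 4β-OH; 5β-OH; 6β- and 8S-O-angeloyl; C10=C11 alkene) | C=C([C@H](CC=C(C)C)OC(=O)/C(C)=C\C)[C@H]1C[C@H](Cl)[C@@](C)(O)[C@@H](O)[C@H]1OC(=O)/C(C)=C\C | intermediate
25 | CNP0333703.2 (1R,3S,4S,5S,6S,8S,10S in the locants of the plan) | C=C([C@H](C[C@@H]1OC1(C)C)OC(=O)/C(C)=C\C)[C@H]1C[C@H](Cl)[C@@](C)(O)[C@@H](O)[C@H]1OC(=O)/C(C)=C\C | target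

**Count and risks**

Total step count: 17. Longest linear sequence: 17 steps from (S)-(+)-carvone (1).

Risk at step 3: weak facial discrimination by the isopropenyl group, so that a large share of the diene is oxygenated on the β face (with some ene hydroperoxide besides). The fallback makes the route stereoconvergent instead of face-selective. Setting out from 4, the syn endoperoxide (1R,4R,7R)-5-methyl-7-(prop-1-en-2-yl)-2,3-dioxabicyclo[2.2.2]oct-5-ene F1 is separated from 5, either as the peroxide or more easily after the amine isomerisation. Et3N (as in step 4) converts it into the cis-hydroxy enone (4R,5R)-4-hydroxy-2-methyl-5-(prop-1-en-2-yl)cyclohex-2-en-1-one F2, whose C6 oxygen is already β. Acylation with retention by the mixed anhydride 14 (conditions of step 9) brings this material back to the route at 8.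

Risk at step 5: slow SN2 displacement by the weakly acidic, hindered angelic acid on the oxyphosphonium ion next to the C1 branch, with recovered alcohol or elimination as the result, or Z-to-E drift of the ester in the presence of the phosphine. The fallback separates inversion from angeloylation. From 6, Mitsunobu reaction with 4-nitrobenzoic acid (PPh3, DIAD) gives the inverted ester (1R,6R)-3-methyl-4-oxo-6-(prop-1-en-2-yl)cyclohex-2-en-1-yl 4-nitrobenzoate F3. K2CO3 in MeOH at 0 °C frees the cis-hydroxy enone F2 (the compound of the preceding fallback), which is angeloylated through 14 and rejoins the route at 8.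

Risk at step 14: attack of hydrazine on the angelate esters, acyl shift from O6 to the new 5-hydroxyl under the basic conditions, or slow hydrazone formation at the hindered ketone. The fallback replaces the diazene fragmentation by a radical one that needs neither base nor the ketone. From 19 (before the oxidation of step 13), 1,1'-thiocarbonyldiimidazole gives the O3-(imidazol-1-ylcarbonothioyl) derivative of 19 F4. Bu3SnH and AIBN in toluene at 80 °C then generate the C3 radical (Barton–McCombie-type deoxygenation), which opens the adjacent oxirane to the C5 alkoxy radical; hydrogen transfer returns to the route at 22.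

Further compounds
F1 | step 3 | (1R,4R,7R)-5-methyl-7-(prop-1-en-2-yl)-2,3-dioxabicyclo[2.2.2]oct-5-ene | C=C(C)[C@H]1C[C@H]2OO[C@@H]1C=C2C
F2 | step 3 | (4R,5R)-4-hydroxy-2-methyl-5-(prop-1-en-2-yl)cyclohex-2-en-1-one | C=C(C)[C@H]1CC(=O)C(C)=C[C@H]1O
F3 | step 5 | (1R,6R)-3-methyl-4-oxo-6-(prop-1-en-2-yl)cyclohex-2-en-1-yl 4-nitrobenzoate | C=C(C)[C@H]1CC(=O)C(C)=C[C@H]1OC(=O)c1ccc(cc1)[N+](=O)[O-]
F4 | step 14 | O3-(imidazol-1-ylcarbonothioyl) derivative of 19 | C=C([C@H](CC=C(C)C)OC(=O)/C(C)=C\C)[C@H]1C[C@@H](OC(=S)n3ccnc3)[C@@]2(C)O[C@H]2[C@H]1OC(=O)/C(C)=C\C
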